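**Plan**
1. Retrosynthetic cuts, in order: (a) benzofuran O1–C2 and C3–C3a (iodophenol plus terminal alkyne); (b) the bond from chromene C6 to the carbinol carbon (aryl 1,2-shift from boron to carbon); (c) the chromene pyran ring (phenol plus 3-methylbut-2-enal) and the methine–alkynyl bond (conjugate alkynylation).
2. Enabling feature: without its aryl group the carbinol carbon (CH3, CH2, OH) is a plain secondary methyl carbinol, so its hindered benzoate can be lithiated at the very C–H the aryl replaces. Chromene C6 (ortho to 7-OMe, para to O1) is an electron-rich aryl that migrates readily from boron. The furan ring of the benzofuran is carried as a silyl-capped C≡C, so no phenol, acetyl or activated arene C–H is present in the organolithium step.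
3. Forward order: chromene ring first (fragment A, aryl boronate); open chain with both stereocentres (fragment B, benzoate); union; benzofuran ring closed last with the unprotected hydroxyacetophenone, so no acid or deprotection follows formation of the acid-labile benzylic carbinol.
4. Stereochemistry (hexyne numbering: C2 = carbinol carbon, C4 = methine): C4 (S) from Rh/(R)-DTBM-SEGPHOS conjugate alkynylation; C2 from Prelog-selective enzymatic reduction (2S), Mitsunobu inversion (2R benzoate) and stereospecific lithiation–borylation–oxidation (aryl takes the place of H, 2R).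

Key step: step 6

Remark: the sense of induction in step 3 is assigned by analogy with rhodium/bisphosphine conjugate additions to (E)-enones; should the (R)-ligand deliver the (R)-ketone, the (S)-ligand is used and nothing else changes.

**Route**

Step 1
Reactants: 1 4-bromo-3-methoxyphenol; 2 3-methylbut-2-enal
Product: 5 6-bromo-7-methoxy-2,2-dimethyl-2H-chromene, via benzodioxaborin 3 (not isolated), via ortho-quinone methide 4 (not isolated)
Conditions: PhB(OH)2 (1.0 equiv), AcOH, toluene, reflux, Dean–Stark
Reagents that add atoms: none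
Why: Phenylboronic acid templates ortho-hydroxyalkylation at the phenol carbon para to OMe (the less hindered ortho site) to give 3, which fragments thermally to ortho-quinone methide 4 that closes by oxa-6π electrocyclisation to the 2H-chromene.

Step 2
Reactants: 5 6-bromo-7-methoxy-2,2-dimethyl-2H-chromene
Product: 6 2-(7-methoxy-2,2-dimethyl-2H-chromen-6-yl)-5,5-dimethyl-1,3,2-dioxaborinane
Conditions: B2neop2 (1.2 equiv), PdCl2(dppf) (3 mol%), KOAc (3 equiv), 1,4-dioxane, 90 °C
Reagents that add atoms: bis(neopentyl glycolato)diboron, CC1(C)COB(OC1)B1OCC(C)(C)CO1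
Why: Miyaura borylation of the aryl bromide should deliver the neopentyl glycol boronate directly, the chromene alkene and aryl ethers being inert to zerovalent palladium and acetate.

Step 3
Reactants: 7 (E)-pent-3-en-2-one; 8 ethynyltri(propan-2-yl)silane (1.5 equiv)
Product: 9 (S)-4-methyl-6-(triisopropylsilyl)hex-5-yn-2-one
Conditions: [Rh(OAc)(C2H4)2]2 (2.5 mol%), (R)-DTBM-SEGPHOS (6 mol%), 1,4-dioxane, 80 °C
Reagents that add atoms: none
Why: Rhodium-catalysed asymmetric conjugate alkynylation, in which the bulky silyl group suppresses alkyne dimerisation and the bisphosphine-bound alkynylrhodium inserts one enantioface of the enone to set C4 as (S).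

Step 4
Reactants: 9 (S)-4-methyl-6-(triisopropylsilyl)hex-5-yn-2-one
Product: 10 (2S,4S)-4-methyl-6-(triisopropylsilyl)hex-5-yn-2-ol
Conditions: ADH-A (alcohol dehydrogenase from Rhodococcus ruber), NADH (cat.), 2-propanol (15% v/v), phosphate buffer pH 7.5, 30 °C
Reagents that add atoms: none
Why: Enzymatic transfer hydrogenation of a methyl ketone following the Prelog rule should deliver hydride to the re face and give the (2S)-alcohol under catalyst control, independent of the remote C4 centre.

Step 5
Reactants: 10 (2S,4S)-4-methyl-6-(triisopropylsilyl)hex-5-yn-2-ol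
Product: 11 (2R,4S)-4-methyl-6-(triisopropylsilyl)hex-5-yn-2-yl 2,4,6-triisopropylbenzoate
Conditions: 2,4,6-triisopropylbenzoic acid (1.5 equiv), PPh3 (1.5 equiv), DIAD (1.5 equiv), THF, 0 °C → rt
Reagents that add atoms: 2,4,6-triisopropylbenzoic acid, CC(C)c1cc(C(C)C)c(C(=O)O)c(C(C)C)c1
Why: Mitsunobu esterification proceeds by SN2 attack of the carboxylate on the alkoxyphosphonium ion, so C2 is inverted to (R) while the hindered acyl group that direct acylation installs poorly is introduced.

Step 6
Reactants: 11 (2R,4S)-4-methyl-6-(triisopropylsilyl)hex-5-yn-2-yl 2,4,6-triisopropylbenzoate; 6 2-(7-methoxy-2,2-dimethyl-2H-chromen-6-yl)-5,5-dimethyl-1,3,2-dioxaborinane (2 equiv)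
Product: 15 (2R,4S)-2-(7-methoxy-2,2-dimethyl-2H-chromen-6-yl)-4-methyl-6-(triisopropylsilyl)hex-5-yn-2-ol, via lithiated benzoate 12 (not isolated), via boronate complex 13 (not isolated), via tertiary boronic ester 14 (not isolated)
Conditions: sBuLi (1.6 equiv), TMEDA (6 equiv), CPME, −60 °C; then 6, −60 °C → rt → 45 °C; then NaOH (2 M aq), H2O2 (30%), THF, 0 °C → rt
Reagents that add atoms: hydrogen peroxide, OO
Why: Complexation of sBuLi/TMEDA to the benzoate carbonyl directs deprotonation to the adjacent C2–H with retention and gives the configurationally stable, dipole-stabilised tertiary alkyllithium 12, which is borylated by 6 with retention to ate complex 13; on warming, the electron-rich chromen-6-yl group shifts from boron to C2 antiperiplanar to the departing triisopropylbenzoate (inversion at carbon), forming the aryl–C2 bond of 14, whose C–B bond is then oxidised with retention. The closest known reaction type is the lithiation–borylation of secondary dialkyl 2,4,6-triisopropylbenzoates with aryl neopentyl glycol boronic esters (a Matteson-type 1,2-metalate rearrangement) followed by alkaline peroxide oxidation. No ring is closed. The new fully substituted stereocentre C2 is controlled entirely by the configuration of the benzoate: retention, retention, inversion, retention amounts to replacement of H by aryl with retention, so (2R)-11 should give (2R)-15, and C4 is a spectator. The step needs lithiation at C2–H and not at the propargylic C4–H or an arene, which is secured by the carbonyl-directed deprotonation, by the silyl cap on the alkyne and by the absence of benzofuran, phenol and acetyl groups at this stage; it also needs aryl and not oxygen migration, which the high migratory aptitude of the dialkoxy-substituted aryl secures. The excess of 6 consumes surplus sBuLi and should be recoverable.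

Step 7
Reactants: 15 (2R,4S)-2-(7-methoxy-2,2-dimethyl-2H-chromen-6-yl)-4-methyl-6-(triisopropylsilyl)hex-5-yn-2-ol
Product: 16 (2R,4S)-2-(7-methoxy-2,2-dimethyl-2H-chromen-6-yl)-4-methylhex-5-yn-2-ol
Conditions: TBAF (1.2 equiv), THF, 0 °C → rt
Reagents that add atoms: none
Why: Fluoride-induced protodesilylation of the alkynylsilane is basic and non-acidic, so the ionisable benzylic carbinol and the chromene should be untouched.

Step 8
Reactants: 17 1-(2,4-dihydroxyphenyl)ethanone
Product: 18 1-(2,4-dihydroxy-5-iodophenyl)ethanone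
Conditions: ICl (1.05 equiv), AcOH, rt
Reagents that add atoms: iodine monochloride, ClI
Why: Electrophilic aromatic iodination should occur at C5 (ortho to the 4-OH, para to the 2-OH), the less hindered of the two activated positions under acidic conditions.

Step 9
Reactants: 16 (2R,4S)-2-(7-methoxy-2,2-dimethyl-2H-chromen-6-yl)-4-methylhex-5-yn-2-ol; 18 1-(2,4-dihydroxy-5-iodophenyl)ethanone (1.2 equiv)
Product: 20 1-{6-hydroxy-2-[(2S,4R)-4-hydroxy-4-(7-methoxy-2,2-dimethyl-2H-chromen-6-yl)pentan-2-yl]-1-benzofuran-5-yl}ethanone, via ortho-alkynylphenol 19 (not isolated)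
Conditions: PdCl2(PPh3)2 (5 mol%), CuI (10 mol%), Et3N (4 equiv), DMF, 60 °C, argon
Reagents that add atoms: none
Why: Sonogashira coupling forms the C3–C3a bond and the adjacent 4-OH then adds 5-endo-dig across the metal-activated alkyne to form O1–C2 (Castro–Stephens-type benzofuran synthesis); no stereocentre is touched and the medium is basic, so the carbinol should not ionise.

**Compound list**
1 | 4-bromo-3-methoxyphenol | COc1cc(O)ccc1Br | starting material
2 | 3-methylbut-2-enal | CC(C)=CC=O | starting material
3 | 6-bromo-7-methoxy-4-(2-methylprop-1-en-1-yl)-2-phenyl-4H-1,3,2-benzodioxaborinine (racemic at C4) | COc1cc2OB(c3ccccc3)OC(C=C(C)C)c2cc1Br | intermediate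
4 | 4-bromo-3-methoxy-6-(3-methylbut-2-en-1-ylidene)cyclohexa-2,4-dien-1-one | O=C1C=C(OC)C(Br)=CC1=CC=C(C)C | intermediate
5 | 6-bromo-7-methoxy-2,2-dimethyl-2H-chromene | COc1cc2OC(C)(C)C=Cc2cc1Br | intermediate
6 | 2-(7-methoxy-2,2-dimethyl-2H-chromen-6-yl)-5,5-dimethyl-1,3,2-dioxaborinane | COc1cc2OC(C)(C)C=Cc2cc1B1OCC(C)(C)CO1 | intermediate
7 | (E)-pent-3-en-2-one | C/C=C/C(C)=O | starting material
8 | ethynyltri(propan-2-yl)silane | C#C[Si](C(C)C)(C(C)C)C(C)C | starting material
9 | (S)-4-methyl-6-(triisopropylsilyl)hex-5-yn-2-one | CC(=O)C[C@H](C)C#C[Si](C(C)C)(C(C)C)C(C)C | intermediate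
10 | (2S,4S)-4-methyl-6-(triisopropylsilyl)hex-5-yn-2-ol | C[C@H](O)C[C@H](C)C#C[Si](C(C)C)(C(C)C)C(C)C | intermediate
11 | (2R,4S)-4-methyl-6-(triisopropylsilyl)hex-5-yn-2-yl 2,4,6-triisopropylbenzoate | C[C@@H](OC(=O)c1c(C(C)C)cc(C(C)C)cc1C(C)C)C[C@H](C)C#C[Si](C(C)C)(C(C)C)C(C)C | intermediate
12 | [(2R,4S)-4-methyl-2-(2,4,6-triisopropylbenzoyloxy)-6-(triisopropylsilyl)hex-5-yn-2-yl]lithium | C[C@@]([Li])(OC(=O)c1c(C(C)C)cc(C(C)C)cc1C(C)C)C[C@H](C)C#C[Si](C(C)C)(C(C)C)C(C)C | intermediate
13 | lithium (2,2-dimethylpropane-1,3-diolato)(7-methoxy-2,2-dimethyl-2H-chromen-6-yl)[(2R,4S)-4-methyl-2-(2,4,6-triisopropylbenzoyloxy)-6-(triisopropylsilyl)hex-5-yn-2-yl]borate | C[C@@]([B-]1(c2cc3C=CC(C)(C)Oc3cc2OC)OCC(C)(C)CO1)(OC(=O)c1c(C(C)C)cc(C(C)C)cc1C(C)C)C[C@H](C)C#C[Si](C(C)C)(C(C)C)C(C)C.[Li+] | intermediate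
14 | 2-[(2S,4S)-2-(7-methoxy-2,2-dimethyl-2H-chromen-6-yl)-4-methyl-6-(triisopropylsilyl)hex-5-yn-2-yl]-5,5-dimethyl-1,3,2-dioxaborinane | C[C@](B1OCC(C)(C)CO1)(c1cc2C=CC(C)(C)Oc2cc1OC)C[C@H](C)C#C[Si](C(C)C)(C(C)C)C(C)C | intermediate
15 | (2R,4S)-2-(7-methoxy-2,2-dimethyl-2H-chromen-6-yl)-4-methyl-6-(triisopropylsilyl)hex-5-yn-2-ol | COc1cc2c(cc1[C@](C)(O)C[C@H](C)C#C[Si](C(C)C)(C(C)C)C(C)C)C=CC(C)(C)O2 | intermediate
16 | (2R,4S)-2-(7-methoxy-2,2-dimethyl-2H-chromen-6-yl)-4-methylhex-5-yn-2-ol | COc1cc2c(cc1[C@](C)(O)C[C@H](C)C#C)C=CC(C)(C)O2 | intermediate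
17 | 1-(2,4-dihydroxyphenyl)ethanone | CC(=O)c1ccc(O)cc1O | starting material
18 | 1-(2,4-dihydroxy-5-iodophenyl)ethanone | CC(=O)c1cc(I)c(O)cc1O | intermediate
19 | 1-{2,4-dihydroxy-5-[(3S,5R)-5-hydroxy-5-(7-methoxy-2,2-dimethyl-2H-chromen-6-yl)-3-methylhex-1-yn-1-yl]phenyl}ethanone | COc1cc2c(cc1[C@](C)(O)C[C@H](C)C#Cc1cc(C(C)=O)c(O)cc1O)C=CC(C)(C)O2 | intermediate
20 | 1-{6-hydroxy-2-[(2S,4R)-4-hydroxy-4-(7-methoxy-2,2-dimethyl-2H-chromen-6-yl)pentan-2-yl]-1-benzofuran-5-yl}ethanone (CNP0233723.2) | COc1cc2c(cc1[C@](C)(O)C[C@H](C)c1cc3cc(C(C)=O)c(O)cc3o1)C=CC(C)(C)O2 | target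

**Totals**
Total steps: 9. Longest linear sequence: 6 (steps 3, 4, 5, 6, 7, 9).

**Steps most likely to fail**

Step 6. Lithiation at C2–H may be slower than deprotonation at the propargylic C4–H (epimerisation or allenyl formation). The α-oxyalkyllithium may also add 4-exo to the silylalkyne, or the ortho-methoxy aryl boronate may form the ate complex too slowly for migration to compete with decomposition. Fallback, setting out from 5 and 9 and returning at 15: bromide 5 undergoes bromine–lithium exchange (nBuLi, THF, −78 °C) to 6-lithio-7-methoxy-2,2-dimethyl-2H-chromene F1, which is added to ketone 9 at −78 °C. Little 1,3-induction is expected, so 15 should form together with (2S,4S)-2-(7-methoxy-2,2-dimethyl-2H-chromen-6-yl)-4-methyl-6-(triisopropylsilyl)hex-5-yn-2-ol F2, and the two diastereomers are separated by chromatography on base-washed silica. 15 then enters step 7.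

Step 3. Enantioface discrimination may be poor because the β-substituent is only a methyl group, and alkyne dimerisation may outrun conjugate addition. Fallback, setting out from 7 and 8 and returning at 10: 8 is deprotonated with nBuLi to lithium (triisopropylsilyl)acetylide F3 and transmetalated with Et2AlCl to diethyl[(triisopropylsilyl)ethynyl]alane F4. F4 adds in conjugate fashion to the s-cis conformer of 7 (alkynylalane conjugate addition) through diethyl{[4-methyl-6-(triisopropylsilyl)hex-2-en-5-yn-2-yl]oxy}alane F5, which on aqueous work-up gives racemic 4-methyl-6-(triisopropylsilyl)hex-5-yn-2-one F6. Reduction under the conditions of step 4 should give 10 and (2S,4R)-4-methyl-6-(triisopropylsilyl)hex-5-yn-2-ol F7, which are separated by chromatography; 10 continues with step 5.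

Step 4. The enzyme may not accept the lipophilic silyl-bearing ketone (low conversion) or may bind it in the reversed orientation (erosion of selectivity). Fallback, setting out from 9 and returning at 10: Corey–Bakshi–Shibata reduction with (R)-2-methyl-CBS-oxazaborolidine (10 mol%) and BH3·SMe2 in THF at −30 °C, expected to favour 10 only moderately for a methyl/primary-alkyl ketone. The minor (2R,4S)-4-methyl-6-(triisopropylsilyl)hex-5-yn-2-ol F8 is removed by chromatography, and 10 continues with step 5.

**Further compounds**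
F1 | step 6 | 6-lithio-7-methoxy-2,2-dimethyl-2H-chromene | COc1cc2OC(C)(C)C=Cc2cc1[Li]
F2 | step 6 | (2S,4S)-2-(7-methoxy-2,2-dimethyl-2H-chromen-6-yl)-4-methyl-6-(triisopropylsilyl)hex-5-yn-2-ol | COc1cc2c(cc1[C@@](C)(O)C[C@H](C)C#C[Si](C(C)C)(C(C)C)C(C)C)C=CC(C)(C)O2
F3 | step 3 | lithium (triisopropylsilyl)acetylide | [Li]C#C[Si](C(C)C)(C(C)C)C(C)C
F4 | step 3 | diethyl[(triisopropylsilyl)ethynyl]alane | CC[Al](CC)C#C[Si](C(C)C)(C(C)C)C(C)C
F5 | step 3 | diethyl{[4-methyl-6-(triisopropylsilyl)hex-2-en-5-yn-2-yl]oxy}alane | CC[Al](CC)OC(C)=CC(C)C#C[Si](C(C)C)(C(C)C)C(C)C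
F6 | step 3 | racemic 4-methyl-6-(triisopropylsilyl)hex-5-yn-2-one | CC(=O)CC(C)C#C[Si](C(C)C)(C(C)C)C(C)C
F7 | step 3 | (2S,4R)-4-methyl-6-(triisopropylsilyl)hex-5-yn-2-ol | C[C@H](O)C[C@@H](C)C#C[Si](C(C)C)(C(C)C)C(C)C
F8 | step 4 | (2R,4S)-4-methyl-6-(triisopropylsilyl)hex-5-yn-2-ol | C[C@@H](O)C[C@H](C)C#C[Si](C(C)C)(C(C)C)C(C)C
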